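Start from a neighbour: the flask charged with 5.5 mM of protonated nucleophile waits for the end, so reckon this recipe first.

electrophile 2.0 mM; free base 4.00 mM; protonated nucleophile 2.20 mM; time 80 s

    electrophile + nucleophile → acid set free + target (k1 = 79 /M/s)
    acid set free + free base ⇌ salt of the base, settled at all times (K2 = 1.1 × 10⁶ /M)
    nucleophile + acid set free ⇌ protonated nucleophile, settled at all times (K3 = 3.7 × 10⁶ /M)
    nucleophile + acid set free ⇌ idle adduct, settled at all times (K4 = 44000 /M)
    2 electrophile → homo dimer (k5 = 11 /M/s)

1. part of the electrophile that has reacted at 80 s
2. share of free nucleophile in free nucleophile and protonated nucleophile together, at 80 s

Free base and nucleophile compete for the same acid, so divide their two balances: free over protonated nucleophile equals free base over salt of the base, times the acid split, the balance constant of the base over that of the nucleophile, 0.297. Leave out the idle adduct, which hardly touches c.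

Put the split on the charge: 46.4% of the nucleophile comes free at the start. The electrophile then goes to target and to homo dimer at a rate ratio of 1.83, so give target 64.7% of what reacts.

Suppose all of it reacts. Each target uses one nucleophile and sets one acid free, and the split then leaves 5.15% of the nucleophile charge free. Hold that level steady (pseudo-first-order), keep the dimer loss beside it, and 86.1% reacts in 80 s.

That supposition is the weak link, so put this part in its place. Free nucleophile becomes 8.11% of the charge, which gives fr 16.4% and c 89.6%. Commit to these, with c on the low side, since free nucleophile stood higher at the start than this held level.

The forecast says c 92% and fr 15%, on the ground that "The base and nucleophile share the acid". It stands higher than my c and lower than my fr.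

The flask gives c 92.1% and fr 15.1%, so the forecast holds; with the rest held, c moves 5 points at 52.1 s of run time or 2.15 mM of free base. At 80.0 s this flask reads free base 37.3% of its charge and salt of the base 2.51 mM, which the split restates as fr 15.1%. On the neighbour's charge the split frees 29.9% of the nucleophile at the start, target takes 74.7%, and the same two passes hold 4.70% free for c 92.9%, then 5.93% free for c 94.9% and fr 7.94%. The neighbour's run gives c 96.4% and fr 6.63%.

The constants were drawn at random within sensible limits.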